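Slowness was the first thing the earlier runs showed me, so here are the flasks and readings I reckoned from.

| flask | solid substrate | temperature | remark | time |
|---|---|---|---|---|
| north | 0.050 M | 18 °C | run made earlier |  |
| north-west | 0.20 M | 34 °C | run made earlier |  |
| teal | 0.10 M |  | at 40 °C throughout | 150 min |
| blue | 0.10 M |  | at 40 °C until 40 min, from then on at 10 °C | 80 min |

| run | time / min | target / % | isomer of the product / % |
|---|---|---|---|
| north | 25.0 | 26.2 | 0.6 |
| north | 40.0 | 44.0 | 1.5 |
| north | 60.0 | 64.4 | 2.8 |
| north | 120 | 77.8 | 5.2 |
| north | 180 | 82.4 | 5.6 |
| north | 240 | 86.0 | 5.7 |
| north-west | 15.0 | 10.2 | 1.0 |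
| north-west | 30.0 | 22.7 | 2.1 |
| north-west | 50.0 | 40.2 | 4.2 |
| north-west | 60.0 | 48.7 | 4.8 |
| north-west | 80.0 | 66.0 | 6.9 |
| north-west | 90.0 | 74.8 | 8.2 |

(standard deviation of a reading: 0.3 percentage points)

- which of the two ends with the higher share of target in all that became target or isomer of the product or third product ("neither" if they lie within 2 percentage points) (teal / blue / neither)
- share of target in all that became target or isomer of the product or third product, teal
- share of target in all that became target or isomer of the product or third product, blue

- solid substrate is a solid; its amount is given per volume of the solution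
- at the start none of the solid substrate is in solution
- in a conversion other conformer counts as not yet reacted; third conformer counts as reacted
- what has only dissolved of solid substrate counts as not reacted

In the north-west run the products grew in a nearly straight line at 0.00194 M min⁻¹, while the cooler north run went slower, at 5.77 × 10⁻⁴ M min⁻¹. I read this as product being fed at a steady, slow pace, and I solved the two ends.

The last readings give isomer over target as 0.0663 in the north run and 0.110 in the north-west run. Carrying the logarithm of that ratio straight along the temperature gave 0.132 at 40 °C and 0.0515 at 10 °C. With the product made at the hot end, the share of target, or selectivity, would be 88.3%; with it made at the cold end, 95.1%. Third product was never read, so both shares stand a little high.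

Teal is the hot end, and blue lies between the ends, according to how much is still unmade at the switch. Taking the north-west rate as a floor, I estimated that 77.6% of blue's charge would be product by 40 min. This gives the cooling gap, the unmade part at the switch times the difference between the two end shares: 1.5 percentage points. That is below the margin of 2 points, so I committed to neither.

The forecast also said neither, with 88% for teal and 89% for blue, in the words “blue makes most of its product before cooling”. The flask gave 87.3% for teal and 88.0% for blue, so neither.

    starting material ⇌ other conformer (K = 0.590, k = 0.170 min⁻¹, Ea = 95.0 kJ mol⁻¹, ΔH = 7.00 kJ mol⁻¹)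
    starting material → target (k = 0.660 min⁻¹, Ea = 85.0 kJ mol⁻¹)
    other conformer → isomer of the product (k = 0.330 min⁻¹, Ea = 99.0 kJ mol⁻¹)
    other conformer ⇌ third conformer (K = 0.120, k = 0.420 min⁻¹, Ea = 79.0 kJ mol⁻¹, ΔH = −41.0 kJ mol⁻¹)
    third conformer → third product (k = 0.390 min⁻¹, Ea = 78.0 kJ mol⁻¹)
    starting material ⇌ dormant form (K = 1.70, k = 0.220 min⁻¹, Ea = 85.0 kJ mol⁻¹, ΔH = 0 kJ mol⁻¹)
    solid substrate ⇌ starting material, rate k7*(cs7 - [starting material]) while solid is left; crystals form when [starting material] > cs7 (solubility = 15.0 mM, k = 0.200 min⁻¹)
    (constants at 40 °C)

Teal had come to rest by 150 min, with 0% of its charge left, and its share at 1500 min was still 87.3%. Blue had not: at 80.0 min it still held 5.47% as dormant form and 2.50% as starting material. Left until 800 min, blue stood 0.40 points above teal's share at 1500 min, still inside the cooling gap of 1.5 points. Blue's target rose from 80.2% to 87.0%, while its share moved from 88.0% to 87.7%.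

The readings stem from a simulated flask with made-up constants; the scatter is artificial.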